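**Plan**

- Retrosynthesis: the two phenols are unmasked from benzyl ethers and the C4 carbinol is traced back to a C4 ketone; the C8–acyl bond is then cut (Friedel–Crafts); finally O1–C8a and C4a–C4 are cut together, giving an aryne of ring A and 3-methylbut-2-enoic acid, with O1–C2 falling to an oxa-Michael closure in the same flask.
- Enabling feature: on the hexasubstituted ring A the pyran oxygen O1 (on C8a) and the carbinol carbon C4 (on C4a) are ortho neighbours, C4a is flanked by the C5 oxygen and C8a by C8. An aryne across C8a–C4a with C5–OMe and C8–H is polarised to take oxygen at C8a and carbon at C4a. The 1,3,5-oxygen pattern (C5, C7, C8a) lets its silyl triflate come from a symmetric phenol with two equivalent ortho positions.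
- Forward: 2,6-dimethoxytoluene → symmetric phenol → aryne precursor → aryne C–O insertion/oxa-Michael builds pyranone ring B on ring A → demethylation → C8 acylation (last substituent of ring A) → benzylation → reduction → debenzylation.
- Stereochemistry: the single stereocentre C4 (R) comes from catalyst-controlled asymmetric transfer hydrogenation of the C4 ketone with RuCl[(R,R)-TsDPEN](p-cymene), run after benzylation so that only the ring ketone should react.

Key step: step 4

Assumption: chroman numbering is used (O1, C2 with the gem-dimethyl group, C3, C4 carbinol, C4a, C5–OH, C6–Me, C7–OH, C8 acyl, C8a); the C4 centre of the given SMILES is R.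

**Route**

Step 1
Reactants: 1 2,6-dimethoxytoluene
Product: 3 3,5-dimethoxy-4-methylphenol, via arylboronate 2 (not isolated)
Conditions: [Ir(OMe)(cod)]2 (1.5 mol%), dtbpy (3 mol%), B2pin2 (0.55 equiv), THF, 80 °C; then Oxone (KHSO5·0.5KHSO4·0.5K2SO4), acetone/H2O, rt
Reagents that add atoms: bis(pinacolato)diboron, CC1(C)OB(OC1(C)C)B1OC(C)(C)C(C)(C)O1 (boron of 2); potassium peroxymonosulfate KHSO5 from Oxone, [K+].OOS(=O)(=O)[O-] (phenol oxygen)
Why: [Ir(OMe)(cod)]2/dtbpy C–H borylation is sterically controlled and 1 has only one C–H without an ortho substituent (para to the methyl), so boron should go there and the C–B bond is then oxidised in place (one-pot Hartwig–Miyaura borylation/oxidation to a phenol).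

Step 2
Reactants: 3 3,5-dimethoxy-4-methylphenol
Product: 4 2-bromo-3,5-dimethoxy-4-methylphenol
Conditions: NBS (1.0 equiv), CH2Cl2, −78 → 0 °C
Reagents that add atoms: N-bromosuccinimide, O=C1CCC(=O)N1Br
Why: Electrophilic aromatic bromination ortho to the free hydroxyl; the two open positions of the symmetric phenol are equivalent, so one equivalent of NBS at low temperature should give a single monobromide.

Step 3
Reactants: 4 2-bromo-3,5-dimethoxy-4-methylphenol
Product: 7 3,5-dimethoxy-4-methyl-2-(trimethylsilyl)phenyl trifluoromethanesulfonate, via aryl silyl ether 5 (not isolated), via lithium silylphenolate 6 (not isolated)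
Conditions: HMDS, THF, 70 °C, then evaporate; n-BuLi (1.1 equiv), THF, −78 °C; Tf2O (1.2 equiv), −78 °C → rt
Reagents that add atoms: hexamethyldisilazane, C[Si](C)(C)N[Si](C)(C)C; n-butyllithium, [Li]CCCC (lithium of 6); trifluoromethanesulfonic anhydride, O=S(=O)(OS(=O)(=O)C(F)(F)F)C(F)(F)F
Why: O-silylation, bromine–lithium exchange and a 1,3 O-to-C silyl shift (retro-Brook rearrangement) should move the silyl group to the ortho carbon, and the lithium phenolate released is trapped as the triflate, the standard entry to a Kobayashi aryne precursor.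

Step 4
Reactants: 7 3,5-dimethoxy-4-methyl-2-(trimethylsilyl)phenyl trifluoromethanesulfonate; 8 3-methylbut-2-enoic acid
Product: 11 5,7-dimethoxy-2,2,6-trimethylchroman-4-one, via aryne 9 (not isolated), via hydroxyaryl enone 10 (not isolated)
Conditions: 8 (1.5 equiv), CsF (4 equiv), THF, 125 °C, sealed tube
Reagents that add atoms: none
Why: Fluoride strips the silyl group and triflate leaves to give aryne 9, whose C8a–C4a triple bond is distorted by the inductively withdrawing C5 methoxy group, so the oxygen of cesium 3-methylbut-2-enoate should add at the distal, unhindered C8a and the aryl anion should arise at C4a next to that methoxy group. The anion then adds to the ester carbonyl (4-exo-trig) and the benzoxete alkoxide collapses by C–O scission, so the net event is insertion of the aryne into the acid C–O bond, giving the phenolate of enone 10 with the O1–C8a and C4a–C4 bonds made together. Ring B then closes by 6-endo-trig oxa-Michael addition of the C8a phenolate to the β,β-dimethyl enone, helped by the gem-dimethyl group. The closest known reaction type is the aryne C–O insertion of carboxylic acids to 2-hydroxyaryl ketones, which with α,β-unsaturated acids runs on to 4-chromanones. No stereocentre is formed; the selectivity needed is regiochemical (oxygen at C8a, acyl carbon at C4a) and should be secured by the C5–OMe/C8–H pair flanking the aryne, while the high temperature favours acyl transfer over protonation of the aryl anion.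

Step 5
Reactants: 11 5,7-dimethoxy-2,2,6-trimethylchroman-4-one
Product: 12 5,7-dihydroxy-2,2,6-trimethylchroman-4-one
Conditions: BBr3 (4 equiv), CH2Cl2, −78 °C → rt; aqueous work-up
Reagents that add atoms: none
Why: Lewis-acid cleavage of aryl methyl ethers (BBr3 demethylation); the C5 methoxy group is chelation-assisted by the C4 carbonyl, and the ring oxygen O1, a vinylogous ester oxygen, should be too weakly basic to be cleaved.

Step 6
Reactants: 12 5,7-dihydroxy-2,2,6-trimethylchroman-4-one; 13 3-phenylpropanoyl chloride
Product: 14 5,7-dihydroxy-2,2,6-trimethyl-8-(3-phenylpropanoyl)chroman-4-one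
Conditions: 13 (1.3 equiv), AlCl3 (4 equiv), PhNO2/1,2-dichloroethane, 0 → 50 °C; cold dilute HCl work-up
Reagents that add atoms: none
Why: Friedel–Crafts acylation (directly or through O-acylation and Fries rearrangement) at C8, the only unsubstituted carbon of ring A and ortho or para to all three ring oxygens, as in the second acylation of an acylphloroglucinol.

Step 7
Reactants: 14 5,7-dihydroxy-2,2,6-trimethyl-8-(3-phenylpropanoyl)chroman-4-one
Product: 15 5,7-bis(benzyloxy)-2,2,6-trimethyl-8-(3-phenylpropanoyl)chroman-4-one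
Conditions: BnBr (2.5 equiv), K2CO3 (3 equiv), n-Bu4NI (cat.), DMF, 50 °C
Reagents that add atoms: benzyl bromide, BrCc1ccccc1
Why: Williamson ether synthesis; both phenols are hydrogen-bonded to carbonyls and need gentle heating, and benzylation removes the hydrogen bond from the C4 carbonyl while leaving the C8 ketone as a twisted, doubly ortho-flanked ketone.

Step 8
Reactants: 15 5,7-bis(benzyloxy)-2,2,6-trimethyl-8-(3-phenylpropanoyl)chroman-4-one
Product: 16 1-[(4R)-5,7-bis(benzyloxy)-4-hydroxy-2,2,6-trimethyl-3,4-dihydro-2H-chromen-8-yl]-3-phenylpropan-1-one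
Conditions: RuCl[(R,R)-TsDPEN](p-cymene) (2 mol%), HCO2H/Et3N (5:2), EtOAc, 40 °C
Reagents that add atoms: none
Why: Noyori–Ikariya asymmetric transfer hydrogenation, in which the planar ring-fused aryl ketone at C4 is the privileged substrate while the C8 ketone, flanked by O1 and the C7 benzyloxy group and twisted out of conjugation, should be left, and the (R,R)-ligand should deliver hydride to the Si face of C4 (aryl versus CH2 differentiation, as for 4-chromanone) to set 4R.

Step 9
Reactants: 16 1-[(4R)-5,7-bis(benzyloxy)-4-hydroxy-2,2,6-trimethyl-3,4-dihydro-2H-chromen-8-yl]-3-phenylpropan-1-one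
Product: 17 1-[(4R)-4,5,7-trihydroxy-2,2,6-trimethyl-3,4-dihydro-2H-chromen-8-yl]-3-phenylpropan-1-one
Conditions: H2 (1 atm), 10% Pd/C, EtOAc, rt; filtration, no acid in work-up
Reagents that add atoms: none
Why: Catalytic hydrogenolysis of the two benzyl aryl ethers under neutral conditions should be faster than cleavage of the C4 benzylic C–O bond and should leave the hydrogen-bonded aryl ketone and the C4 stereocentre untouched.

**Compound list**

1 | 2,6-dimethoxytoluene | COc1cccc(OC)c1C | starting material
2 | 2-(3,5-dimethoxy-4-methylphenyl)-4,4,5,5-tetramethyl-1,3,2-dioxaborolane | COc1cc(B2OC(C)(C)C(C)(C)O2)cc(OC)c1C | intermediate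
3 | 3,5-dimethoxy-4-methylphenol | COc1cc(O)cc(OC)c1C | intermediate
4 | 2-bromo-3,5-dimethoxy-4-methylphenol | COc1cc(O)c(Br)c(OC)c1C | intermediate
5 | (2-bromo-3,5-dimethoxy-4-methylphenoxy)trimethylsilane | COc1cc(O[Si](C)(C)C)c(Br)c(OC)c1C | intermediate
6 | lithium 3,5-dimethoxy-4-methyl-2-(trimethylsilyl)phenolate | [Li+].[O-]c1cc(OC)c(C)c(OC)c1[Si](C)(C)C | intermediate
7 | 3,5-dimethoxy-4-methyl-2-(trimethylsilyl)phenyl trifluoromethanesulfonate | COc1cc(OS(=O)(=O)C(F)(F)F)c([Si](C)(C)C)c(OC)c1C | intermediate
8 | 3-methylbut-2-enoic acid | CC(C)=CC(=O)O | starting material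
9 | 3,5-dimethoxy-4-methylbenzyne (1,2-didehydro-3,5-dimethoxy-4-methylbenzene) | COC1=C(C)C(OC)=CC#C1 | intermediate
10 | 1-(6-hydroxy-2,4-dimethoxy-3-methylphenyl)-3-methylbut-2-en-1-one (present as its cesium phenolate) | COc1cc(O)c(C(=O)C=C(C)C)c(OC)c1C | intermediate
11 | 5,7-dimethoxy-2,2,6-trimethylchroman-4-one | COc1cc2OC(C)(C)CC(=O)c2c(OC)c1C | intermediate
12 | 5,7-dihydroxy-2,2,6-trimethylchroman-4-one | Cc1c(O)cc2OC(C)(C)CC(=O)c2c1O | intermediate
13 | 3-phenylpropanoyl chloride | O=C(Cl)CCc1ccccc1 | starting material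
14 | 5,7-dihydroxy-2,2,6-trimethyl-8-(3-phenylpropanoyl)chroman-4-one | Cc1c(O)c(C(=O)CCc2ccccc2)c2OC(C)(C)CC(=O)c2c1O | intermediate
15 | 5,7-bis(benzyloxy)-2,2,6-trimethyl-8-(3-phenylpropanoyl)chroman-4-one | Cc1c(OCc3ccccc3)c(C(=O)CCc3ccccc3)c2OC(C)(C)CC(=O)c2c1OCc1ccccc1 | intermediate
16 | 1-[(4R)-5,7-bis(benzyloxy)-4-hydroxy-2,2,6-trimethyl-3,4-dihydro-2H-chromen-8-yl]-3-phenylpropan-1-one | Cc1c(OCc3ccccc3)c(C(=O)CCc3ccccc3)c2c(c1OCc1ccccc1)[C@H](O)CC(C)(C)O2 | intermediate
17 | 1-[(4R)-4,5,7-trihydroxy-2,2,6-trimethyl-3,4-dihydro-2H-chromen-8-yl]-3-phenylpropan-1-one | Cc1c(O)c(C(=O)CCc2ccccc2)c2c(c1O)[C@H](O)CC(C)(C)O2 | target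

**Totals and risks**

Total step count: 9. Longest linear sequence: 9 steps (from 1; compounds 8 and 13 are purchased).

Steps most likely to fail:

1. Step 4. The aryl anion may be protonated before acyl transfer, so that the sequence stops at the aryl ester, or the carboxylate may add with incomplete regiocontrol. Fallback without an aryne, setting out from 3 and coming back at 11: O-acylation of 3 with 3-methylbut-2-enoyl chloride (Et3N, CH2Cl2, 0 °C) should give 3,5-dimethoxy-4-methylphenyl 3-methylbut-2-enoate F1. This is the same ester that the protonation pathway of step 4 would deliver, so material diverted there can be carried on. Fries rearrangement with oxa-Michael closure through enone 10 (P2O5/MeSO3H, 60 °C) should then give 11; the two ortho positions of F1 are equivalent and the para position carries the methyl group, so only one chromanone can form.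

2. Step 8. The catalyst may fail to discriminate the two ketones, or hydride transfer to the electron-rich C4 carbonyl may be too slow. Fallback that sets C4 before the second ketone exists, setting out from 12 and coming back at 16 (it also bypasses step 6):
   - Benzylation (BnBr, K2CO3, DMF, 50 °C) should give 5,7-bis(benzyloxy)-2,2,6-trimethylchroman-4-one F2.
   - The same transfer hydrogenation (RuCl[(R,R)-TsDPEN](p-cymene), HCO2H/Et3N) should give (4R)-5,7-bis(benzyloxy)-2,2,6-trimethylchroman-4-ol F3.
   - NBS (MeCN, NaHCO3, 0 °C) should brominate C8, the only free position of ring A, to give (4R)-5,7-bis(benzyloxy)-8-bromo-2,2,6-trimethylchroman-4-ol F4.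
   - n-BuLi (1 equiv) then t-BuLi (2 equiv) in THF at −78 °C should give lithium (4R)-5,7-bis(benzyloxy)-8-lithio-2,2,6-trimethylchroman-4-olate F5, which is acylated with N-methoxy-N-methyl-3-phenylpropanamide (aqueous NH4Cl quench) to give 16.

3. Step 9. Over-reduction may occur: hydrogenolysis of the electron-rich benzylic C4–O bond, or partial reduction of the ketone, alongside debenzylation. Fallback with fluoride-labile ethers, setting out from 14 and coming back at 17: silylation (TBSCl, imidazole, DMAP, DMF) should give 5,7-bis(tert-butyldimethylsilyloxy)-2,2,6-trimethyl-8-(3-phenylpropanoyl)chroman-4-one F6. Transfer hydrogenation as in step 8 should give 1-[(4R)-5,7-bis(tert-butyldimethylsilyloxy)-4-hydroxy-2,2,6-trimethyl-3,4-dihydro-2H-chromen-8-yl]-3-phenylpropan-1-one F7. Desilylation with n-Bu4NF/AcOH (THF, 0 °C) should then give 17.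

**Further compounds**

F1 | step 4 | 3,5-dimethoxy-4-methylphenyl 3-methylbut-2-enoate | COc1cc(OC(=O)C=C(C)C)cc(OC)c1C
F2 | step 8 | 5,7-bis(benzyloxy)-2,2,6-trimethylchroman-4-one | Cc1c(OCc2ccccc2)cc2OC(C)(C)CC(=O)c2c1OCc1ccccc1
F3 | step 8 | (4R)-5,7-bis(benzyloxy)-2,2,6-trimethylchroman-4-ol | Cc1c(OCc2ccccc2)cc2c(c1OCc1ccccc1)[C@H](O)CC(C)(C)O2
F4 | step 8 | (4R)-5,7-bis(benzyloxy)-8-bromo-2,2,6-trimethylchroman-4-ol | Cc1c(OCc2ccccc2)c(Br)c2c(c1OCc1ccccc1)[C@H](O)CC(C)(C)O2
F5 | step 8 | lithium (4R)-5,7-bis(benzyloxy)-8-lithio-2,2,6-trimethylchroman-4-olate | Cc1c(OCc2ccccc2)c([Li])c2c(c1OCc1ccccc1)[C@H]([O-])CC(C)(C)O2.[Li+]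
F6 | step 9 | 5,7-bis(tert-butyldimethylsilyloxy)-2,2,6-trimethyl-8-(3-phenylpropanoyl)chroman-4-one | Cc1c(O[Si](C)(C)C(C)(C)C)c(C(=O)CCc2ccccc2)c2OC(C)(C)CC(=O)c2c1O[Si](C)(C)C(C)(C)C
F7 | step 9 | 1-[(4R)-5,7-bis(tert-butyldimethylsilyloxy)-4-hydroxy-2,2,6-trimethyl-3,4-dihydro-2H-chromen-8-yl]-3-phenylpropan-1-one | Cc1c(O[Si](C)(C)C(C)(C)C)c(C(=O)CCc2ccccc2)c2c(c1O[Si](C)(C)C(C)(C)C)[C@H](O)CC(C)(C)O2
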